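## The problem

The target 29 is the diester of an all-trans cyclopentane tetraol with two identical C8 dialdehyde acids: ring C1 carries an acyloxy group, C2 a methyl group, C3 an acyloxymethyl group and C4 a 1,3-dihydroxypropan-2-yl group (1R,2R,3S,4R, every neighbouring pair trans). Each ester oxygen carries the (3S,4E)-4-formyl-3-(2-oxoethyl)hex-4-enoyl chain: C1' ester carbonyl, C2' methylene, C3' stereocentre, the C4'=C5' ethylidene enal, and a 2-oxoethyl branch on C3'. No rings are fused, so the work is one carbocycle with four contiguous centres plus two copies of a branched chain. On the ring, C4 can direct C3 (anti addition to a cyclopentenone) and C3 can direct C2 (enolate alkylation, also the thermodynamic arrangement), but the C1 carbinol trans to the C2 methyl is not what hydride delivery gives cleanly and is best reached by inversion. The two C3' centres lie four and five bonds from the nearest ring stereocentre, cannot be relayed from it, and must both be set S by a catalyst. The four aldehydes (two of them (E)-2-alkylidene enals inside 1,5-dialdehyde arrays) will not survive base, hydride, organometallics or long acid exposure, and a free 1,3-diol must coexist with them, so aldehydes and diol are unveiled last and the two aldehydes of each arm must stay distinguishable until then. The enabling feature is that C3' is β to the ester carbonyl C1' (through C2') and β to an aldehyde carbon (through a methylene): C2'–C3' is the bond an acetate-type carbon nucleophile forms on adding to the β-carbon of an enal, and both such bonds can be made at once from a core bis(malonate).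

## Retrosynthesis

**29 ⇒ 28.** The two C–O bonds of an isopropylidene ketal on the side-chain 1,3-diol are cut last. The ketal keeps the diol out of every acylation, silylation and oxidation, and its removal needs only dilute aqueous acid, which the dialdehyde arms tolerate. Silyl ethers on the diol would not be distinguishable from the arm protecting groups chosen below.

**28 ⇒ 27 ⇒ 26.** The saturated aldehyde of each arm is taken back to a primary alcohol and then to its tert-butyldimethylsilyl ether. A dimethyl acetal in this position would save two steps. It would, however, be a second acetal in the silyl triflate steps that build the ethylidene group, where it would ionise in competition with acetaldehyde dimethyl acetal 24. In the key step, the dienamine formed by γ-deprotonation of the iminium ion could also expel methoxide to a donor-stabilised 5-methoxypentadienyl iminium ion. The silyl ether is inert to the silyl triflate, and its loss from a dienamine would give only an unstabilised dienyl iminium ion. The forward steps must remove silicon and oxidise without touching ketal, esters or enals.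

**26 ⇒ 23 + 24.** The C4'=C5' double bond of each arm is cut as an aldol-type condensation between the α-carbon of a 2-oxoethyl group and a two-carbon electrophile. The aldehyde is used as its enol silane 23 (from dialdehyde 22) and the electrophile as acetaldehyde dimethyl acetal 24, so no free aldehyde enolate is generated next to the esters. The forward reaction must give the E enal, which is the thermodynamic isomer, and must leave C3' alone; C3' has no acidifying neighbour.

**22 ⇒ 20.** The C2'–H bonds are replaced by C2'–CO2allyl. The extra carboxylate makes C2' acidic enough for amine catalysis and is the only group removable later under neutral palladium conditions. Its loss also erases the uncontrolled C2' centres.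

**20 ⇒ 15 + 19 (key cut).** Both C2'–C3' bonds are cut, giving the core bis(allyl malonate) 15 and two molecules of enal 19. Against esterifying the core with a preformed chiral acid, this cut builds both arms and both C3' centres in one catalytic operation from a nucleophile with no stereocentre in the arm. The precursor 15 is simpler by sixteen skeletal atoms and two stereocentres. The forward reaction must be 1,4-selective, add once per malonate, and set both C3' centres from the catalyst alone.

**19 ⇒ 17 + 18; 17 ⇒ 16.** The C2=C3 bond of the enal is cut by cross-metathesis into silyl ether 17 and crotonaldehyde 18; 17 comes from but-3-en-1-ol 16. This avoids a β-silyloxy aldehyde and a formyl ylide.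

**15 ⇒ 11 + 14; 14 ⇒ 12 + 13.** The two ester C–O bonds are cut to two molecules of allyl hydrogen malonate 14 (from Meldrum's acid 12 and allyl alcohol 13) and the ring diol. The diol chosen is the C1 epimer 11, because a bulky hydride gives the cis-2-methyl carbinol reliably. A Mitsunobu esterification then acylates the primary hydroxyl and inverts C1 while acylating it. One operation therefore installs both malonates and corrects the only ring centre not set by its neighbours.

**11 ⇒ 9 ⇒ 8.** The hydroxymethyl group is taken back to a vinyl group (ozonolysis with reductive work-up) and the carbinol to ketone 8. Vinyl is the hydroxymethyl equivalent that is best behaved in copper-mediated conjugate addition.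

**8 ⇒ 6.** The C3–vinyl and C2–methyl bonds are cut together: conjugate addition of a vinyl copper nucleophile to enone 6 anti to the C4 substituent, then methylation of the enolate anti to the new vinyl group. A ring contraction of a monoterpene cyclohexenone was weighed against this. It would deliver the methyl on a tetrasubstituted alkene and leave C2 and C3 to a face-selective hydrogenation, whereas here each centre is set anti to its neighbour.

**6 ⇒ 5 ⇒ 4 ⇒ 3 ⇒ 1 + 2.** The dioxanyl group is a reduced, ketal-protected malonate. The C4–C bond is cut by allylic alkylation of the enzymatically desymmetrised hydroxy acetate 1 with dimethyl malonate 2, which proceeds with net retention and fixes C4 as R. Reduction (4), ketalisation (5) and allylic oxidation (6) follow.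

## Roads not taken

**Alternative 1:** The ring bond between the acyloxymethyl-bearing carbon and the diol-bearing carbon would be cut. Dimethyl 2-[(3R,4E)-3-(tert-butyldimethylsilyloxy)-4-methyl-6-oxohex-4-en-1-ylidene]propanedioate A1 would be treated with a chiral imidazolidinone salt and a dihydropyridine hydride donor. Hydride adds to the methyl-bearing β-carbon and the resulting enamine carbon closes 5-exo-trig onto the alkylidene malonate, giving the cyclopentane aldehyde A2.
- Merits: the ring and three centres form in one step; the malonate is the latent 1,3-diol and the aldehyde the latent hydroxymethyl group. The carbinol configuration is carried in from A1, so no inversion is needed. In that respect it is better than the chosen core route, which spends a reduction and an invertive esterification on C1.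
- Weak points: A1 needs its own enantioselective synthesis of a γ-silyloxy, β,β-disubstituted enal. Alkylidene malonates can themselves be reduced by dihydropyridine donors. The all-trans outcome depends on an untested match between the catalyst and the silyloxy centre.
- Comparison: it solves only the core; the arms would still need the conjugate addition used here. The chosen plan sets against it a core built from a commercial enantiopure cyclopentene by substrate-controlled steps of known sense.

**Alternative 2:** The ring bond between the carbinol carbon and the methyl-bearing carbon would be cut. Cathodic one-electron reduction of (3R,4R)-4-[(benzyloxy)methyl]-3-(2,2-dimethyl-1,3-dioxan-5-yl)hex-5-enal A3 gives a ketyl that adds 5-exo-trig to the inner vinyl carbon. The exocyclic radical is reduced and protonated to the methyl group, giving cyclopentanol A4.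
- Merits: the trans methyl/hydroxyl pair, the weak spot of the chosen core route, is formed directly, with no reagents beyond electrons and protons. Hydrogenolysis of A4 would give the all-trans diol F5, which a plain carbodiimide esterification converts into 15.
- Weak points: aldehyde ketyls facing unactivated terminal alkenes tend to dimerise or be reduced further. A3 carries two adjacent acyclic stereocentres that must be made by asymmetric synthesis. The relative configuration of the new centres rests on a cyclisation transition state, not on a ring.
- Comparison: better at C1/C2, but it needs electrolysis equipment and a longer acyclic precursor. The chosen plan offers textbook cuprate/enolate stereocontrol on a ring.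

**Alternative 3:** In each arm the C3'–CH2 bond and an O–C acetal bond would be cut. The core bis[(E)-5-oxopent-3-enoate] A5 would react twice as a 1-oxadiene with ethyl vinyl ether A6 under a chiral tridentate Schiff-base chromium chloride complex, (L)CrCl, of trivalent chromium. This closes two cis-2,4-disubstituted 2-ethoxy-3,4-dihydro-2H-pyrans, giving A7.
- Merits: both aldehydes of each arm emerge masked and differentiated at the correct oxidation level, and the enol ether carbon that must take the ethylidene group is already nucleophilic. After the key step this road is shorter than the chosen one, which needs deallylation–decarboxylation, enol silane formation, desilylation and oxidation.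
- Weak points: A5 has a methylene flanked by an ester and an enal and will tautomerise readily. The cycloaddition is established for simple β-alkyl enals, not for two ester-bearing oxadienes on one molecule. The later ethylidenation under Lewis acid would have to discriminate the acetaldehyde acetal from the ring acetals.
- Comparison: the chosen plan offers stable, isolable partners (15 and 19), a well-studied amine catalyst, and no aldehyde-derived acetal in the molecule when the Lewis acid step is run.

Key step: step 12

Assumption: the sense of induction in step 12 follows the usual shielding model of the (E)-iminium ion of (S)-diphenylprolinol trimethylsilyl ether, in which the nucleophile enters opposite the diphenyl(silyloxy)methyl group. Should the arms prove to have the opposite configuration, the enantiomeric amine is used.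

Remark: centres and geometries that form as mixtures and are removed later are written without configuration. These are C2' in 20 and 21, the enol ether geometry in 23, and the two new sp3 centres per arm in 25.

## Steps

Step 1
Reactants: 1 (1S,4R)-cis-4-acetoxycyclopent-2-en-1-ol; 2 dimethyl malonate
Product: 3 dimethyl 2-[(1R,4S)-4-hydroxycyclopent-2-en-1-yl]propanedioate
Conditions: NaH, THF, 0 °C; then Pd(PPh3)4 (3 mol %), THF, 50 °C
Reagents that add atoms: none
Why: Tsuji–Trost allylic alkylation: zerovalent palladium ionises the acetate with inversion and the soft malonate attacks the π-allyl complex anti to the metal at the terminus remote from the hydroxyl, so net retention should give the cis-1,4 product and fix the future ring C4.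

Step 2
Reactants: 3 dimethyl 2-[(1R,4S)-4-hydroxycyclopent-2-en-1-yl]propanedioate
Product: 4 2-[(1R,4S)-4-hydroxycyclopent-2-en-1-yl]propane-1,3-diol
Conditions: LiAlH4, THF, 0 °C to rt; H2O, aq. NaOH work-up
Reagents that add atoms: none
Why: Hydride reduction of both esters to primary alcohols; the isolated ring alkene and the allylic alkoxide are inert to LiAlH4 at this temperature.

Step 3
Reactants: 4 2-[(1R,4S)-4-hydroxycyclopent-2-en-1-yl]propane-1,3-diol
Product: 5 (1S,4R)-4-(2,2-dimethyl-1,3-dioxan-5-yl)cyclopent-2-en-1-ol
Conditions: 2,2-dimethoxypropane, pyridinium p-toluenesulfonate (cat.), acetone, rt; aqueous work-up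
Reagents that add atoms: 2,2-dimethoxypropane COC(C)(C)OC
Why: Thermodynamic ketalisation selects the six-membered 1,3-dioxane of the 2-substituted propane-1,3-diol; the lone secondary hydroxyl cannot close a ring and any mixed ketal on it is lost on aqueous work-up.

Step 4
Reactants: 5 (1S,4R)-4-(2,2-dimethyl-1,3-dioxan-5-yl)cyclopent-2-en-1-ol
Product: 6 (4R)-4-(2,2-dimethyl-1,3-dioxan-5-yl)cyclopent-2-en-1-one
Conditions: activated MnO2, CH2Cl2, rt
Reagents that add atoms: none
Why: Selective oxidation of an allylic alcohol on the oxide surface under neutral conditions, which should leave the γ-stereocentre of the enone untouched.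

Step 5
Reactants: 6 (4R)-4-(2,2-dimethyl-1,3-dioxan-5-yl)cyclopent-2-en-1-one
Product: 8 (2R,3S,4R)-4-(2,2-dimethyl-1,3-dioxan-5-yl)-3-ethenyl-2-methylcyclopentan-1-one, via bromomagnesium enolate 7 (not isolated)
Conditions: CH2=CHMgBr, CuBr·SMe2 (10 mol %), THF, −78 °C; then MeI, DMPU, −78 to 0 °C
Reagents that add atoms: vinylmagnesium bromide C=C[Mg]Br; iodomethane CI
Why: Copper-catalysed conjugate addition occurs anti to the C4 substituent and the regiodefined enolate is methylated anti to the new vinyl group (tandem conjugate addition–enolate alkylation); C2 is α to the ketone, so the trans,trans isomer is also the thermodynamic one.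

Step 6
Reactants: 8 (2R,3S,4R)-4-(2,2-dimethyl-1,3-dioxan-5-yl)-3-ethenyl-2-methylcyclopentan-1-one
Product: 9 (1S,2R,3S,4R)-4-(2,2-dimethyl-1,3-dioxan-5-yl)-3-ethenyl-2-methylcyclopentan-1-ol
Conditions: LiBH(s-Bu)3, THF, −78 °C; then H2O
Reagents that add atoms: none
Why: The bulky trialkylborohydride attacks the face opposite the adjacent methyl group and the C4 substituent (steric approach control), giving the cis-2-methyl carbinol; this epimer is wanted because step 9 inverts C1.

Step 7
Reactants: 9 (1S,2R,3S,4R)-4-(2,2-dimethyl-1,3-dioxan-5-yl)-3-ethenyl-2-methylcyclopentan-1-ol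
Product: 11 (1S,2R,3S,4R)-4-(2,2-dimethyl-1,3-dioxan-5-yl)-3-(hydroxymethyl)-2-methylcyclopentan-1-ol, via hydroxy aldehyde 10 (not isolated)
Conditions: O3, CH2Cl2–MeOH, −78 °C; then NaBH4, −78 °C to rt
Reagents that add atoms: ozone [O-][O+]=O
Why: Ozonolysis of the terminal alkene with borohydride work-up; the transient aldehyde already has the more stable trans,trans arrangement at C3 and is reduced in the same flask.

Step 8
Reactants: 12 Meldrum's acid; 13 allyl alcohol
Product: 14 allyl hydrogen malonate
Conditions: toluene, 100 °C
Reagents that add atoms: none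
Why: Thermal alcoholysis of the dioxanedione: the alcohol opens the ring and acetone is expelled, leaving the malonic half-ester.

Step 9
Reactants: 11 (1S,2R,3S,4R)-4-(2,2-dimethyl-1,3-dioxan-5-yl)-3-(hydroxymethyl)-2-methylcyclopentan-1-ol; 14 allyl hydrogen malonate (two equivalents are incorporated, one on each hydroxyl)
Product: 15 allyl (1R,2R,3S,4R)-3-({[3-(allyloxy)-3-oxopropanoyl]oxy}methyl)-4-(2,2-dimethyl-1,3-dioxan-5-yl)-2-methylcyclopentyl propanedioate
Conditions: 14 (2.5 equiv), PPh3 (2.5 equiv), diisopropyl azodicarboxylate (2.5 equiv), THF, 0 °C to rt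
Reagents that add atoms: allyl hydrogen malonate (second equivalent of 14) C=CCOC(=O)CC(=O)O
Why: Two-fold Mitsunobu esterification: one molecule of 14 acylates the primary hydroxyl, and a second displaces the secondary oxyphosphonium ion with SN2 inversion, converting 1S into 1R and completing the all-trans ring. The carboxylic acid is far more acidic than the malonate methylene, so O-acylation should prevail over C-alkylation.

Step 10
Reactants: 16 but-3-en-1-ol
Product: 17 (but-3-en-1-yloxy)(tert-butyl)dimethylsilane
Conditions: t-BuMe2SiCl, imidazole, CH2Cl2, rt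
Reagents that add atoms: tert-butyldimethylsilyl chloride CC(C)(C)[Si](C)(C)Cl
Why: Standard silylation of a primary alcohol.

Step 11
Reactants: 17 (but-3-en-1-yloxy)(tert-butyl)dimethylsilane; 18 (E)-but-2-enal (crotonaldehyde)
Product: 19 (E)-5-[(tert-butyldimethylsilyl)oxy]pent-2-enal
Conditions: second-generation Hoveyda–Grubbs catalyst RuCl2(H2IMes)(=CH-C6H4-2-O-i-Pr) (2 mol %), excess 18, CH2Cl2, 40 °C
Reagents that add atoms: none
Why: Olefin cross-metathesis of a terminal alkene with an electron-poor partner; the conjugated E enal is the thermodynamic product and propene is lost.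

Step 12
Reactants: 15 core bis(allyl malonate); 19 (E)-5-[(tert-butyldimethylsilyl)oxy]pent-2-enal (two equivalents are incorporated, one on each malonate)
Product: 20 bis-Michael adduct: 15 in which each malonate carbon (configuration undefined) carries a (3R)-5-[(tert-butyldimethylsilyl)oxy]-1-oxopentan-3-yl group
Conditions: (S)-2-[diphenyl(trimethylsilyloxy)methyl]pyrrolidine (20 mol %), PhCO2H (20 mol %), 19 (3 equiv), EtOH, 0 °C
Reagents that add atoms: (E)-5-[(tert-butyldimethylsilyl)oxy]pent-2-enal (second equivalent of 19) CC(C)(C)[Si](C)(C)OCC/C=C/C=O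
Why: The amine condenses with enal 19 to an (E)-configured, s-trans iminium ion, one face of which is covered by the diphenyl(trimethylsilyloxy)methyl group; a malonate unit of 15 is deprotonated by benzoate and its C2' adds to the iminium β-carbon (the future C3') from the open face, after which the enamine is protonated and hydrolysed, returning the amine, and the same cycle then runs on the second malonate unit with a second molecule of 19. The closest known reaction type is the diarylprolinol silyl ether-catalysed Michael addition of dialkyl malonates to aliphatic enals, applied here twice to an unsymmetrical malonate diester. No ring is closed. Each C3' centre is controlled by the catalyst alone: the S-configured amine should give the 3R arrangement in 20, which is the 3S arrangement of 29 once the 2-oxoethyl branch carries the ethylidene group, and the ring stereocentres, four or more bonds away from C3', are not expected to interfere, so both arms should receive the same configuration. The C2' centres form as mixtures and are erased in step 13. The step needs 1,4- over 1,2-addition (secured by iminium activation and the soft nucleophile), one addition per malonate (the adduct is a hindered tertiary malonate) and complete conversion of both malonate units (enal in excess). The silyl ether of 19 is a poorer leaving group from a transient dienamine than the alkoxide of an acetal, whose departure a second alkoxy group would assist, which is the reason it is used.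

Step 13
Reactants: 20 bis-Michael adduct
Product: 22 (1R,2R,3S,4R)-3-({[(3R)-5-(tert-butyldimethylsilyloxy)-3-(2-oxoethyl)pentanoyl]oxy}methyl)-4-(2,2-dimethyl-1,3-dioxan-5-yl)-2-methylcyclopentyl (3R)-5-(tert-butyldimethylsilyloxy)-3-(2-oxoethyl)pentanoate, via bis(malonic half-acid) 21 (not isolated)
Conditions: Pd(PPh3)4 (5 mol %), HCO2H, Et3N, 1,4-dioxane, rt; then 100 °C
Reagents that add atoms: none
Why: Tsuji deallylation: zerovalent palladium forms a π-allyl complex from each allyl ester and formate reduces it to propene. The malonic half-acids then lose CO2 on heating through a cyclic transition state, which removes the stereorandom C2' centres while the core esters, silyl ethers and ketal stay intact in the buffered medium.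

Step 14
Reactants: 22 bis(aldehyde)
Product: 23 bis(trimethylsilyl enol ether) of 22 (each 2-oxoethyl group converted into a 2-(trimethylsilyloxy)ethenyl group, E/Z mixture)
Conditions: Me3SiOTf (2.4 equiv), Et3N (3 equiv), CH2Cl2, −20 to 0 °C; non-aqueous work-up (pentane, filtration)
Reagents that add atoms: trimethylsilyl trifluoromethanesulfonate (first equivalent) C[Si](C)(C)OS(=O)(=O)C(F)(F)F; trimethylsilyl trifluoromethanesulfonate (second equivalent) C[Si](C)(C)OS(=O)(=O)C(F)(F)F
Why: Soft enolisation of each aldehyde by silyl triflate and amine; the ester α-positions react far more slowly, and a ketal tolerates these conditions whereas an aldehyde-derived acetal would not.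

Step 15
Reactants: 23 bis(trimethylsilyl enol ether); 24 acetaldehyde dimethyl acetal (excess, one molecule per arm)
Product: 26 (1R,2R,3S,4R)-3-({[(3S,4E)-3-[2-(tert-butyldimethylsilyloxy)ethyl]-4-formylhex-4-enoyl]oxy}methyl)-4-(2,2-dimethyl-1,3-dioxan-5-yl)-2-methylcyclopentyl (3S,4E)-3-[2-(tert-butyldimethylsilyloxy)ethyl]-4-formylhex-4-enoate, via bis(β-methoxy aldehyde) 25 (not isolated)
Conditions: excess 24, Me3SiOTf (10 mol %), CH2Cl2, −78 °C; then DBU, CH2Cl2, 0 °C to rt
Reagents that add atoms: none
Why: Mukaiyama-type aldol addition of an enol silane to an acetal: the silyl triflate ionises 24 to a methoxycarbenium ion that is attacked by the enol silane α-carbon, and the β-methoxy aldehyde then loses methanol by E1cB elimination. The E enal (methyl trans to formyl) is the thermodynamic isomer, and C3' carries no acidifying group, so its configuration is kept.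

Step 16
Reactants: 26 bis(silyl ether) bis(enal)
Product: 27 (1R,2R,3S,4R)-4-(2,2-dimethyl-1,3-dioxan-5-yl)-3-({[(3S,4E)-4-formyl-3-(2-hydroxyethyl)hex-4-enoyl]oxy}methyl)-2-methylcyclopentyl (3S,4E)-4-formyl-3-(2-hydroxyethyl)hex-4-enoate
Conditions: HF·pyridine, pyridine, THF, 0 °C to rt
Reagents that add atoms: none
Why: Fluoride cleavage of primary silyl ethers; the buffered reagent leaves the ketal, the esters and the enals alone.

Step 17
Reactants: 27 diol bis(enal)
Product: 28 (1R,2R,3S,4R)-4-(2,2-dimethyl-1,3-dioxan-5-yl)-3-({[(3S,4E)-4-formyl-3-(2-oxoethyl)hex-4-enoyl]oxy}methyl)-2-methylcyclopentyl (3S,4E)-4-formyl-3-(2-oxoethyl)hex-4-enoate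
Conditions: Dess–Martin periodinane, CH2Cl2, 0 °C to rt
Reagents that add atoms: none
Why: Dess–Martin oxidation of primary alcohols to aldehydes without base; the conjugated formyl group prefers the open form over a lactol, so the hydroxyl should be oxidised to the aldehyde and not to a lactone.

Step 18
Reactants: 28 tetra-aldehyde ketal
Product: 29 (1R,2R,3S,4R)-4-(1,3-dihydroxypropan-2-yl)-3-({[(3S,4E)-4-formyl-3-(2-oxoethyl)hex-4-enoyl]oxy}methyl)-2-methylcyclopentyl (3S,4E)-4-formyl-3-(2-oxoethyl)hex-4-enoate
Conditions: AcOH–H2O–THF (3:1:1), rt to 40 °C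
Reagents that add atoms: none
Why: Acid-catalysed hydrolysis of the isopropylidene ketal of a 1,3-diol; dilute acetic acid should spare the esters, the E enals and the 1,5-dialdehyde arrays.

## Compound list

1 | (1S,4R)-cis-4-acetoxycyclopent-2-en-1-ol | CC(=O)O[C@H]1C=C[C@@H](O)C1 | starting material
2 | dimethyl malonate | COC(=O)CC(=O)OC | starting material
3 | dimethyl 2-[(1R,4S)-4-hydroxycyclopent-2-en-1-yl]propanedioate | COC(=O)C(C(=O)OC)[C@H]1C=C[C@@H](O)C1 | intermediate
4 | 2-[(1R,4S)-4-hydroxycyclopent-2-en-1-yl]propane-1,3-diol | OCC(CO)[C@H]1C=C[C@@H](O)C1 | intermediate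
5 | (1S,4R)-4-(2,2-dimethyl-1,3-dioxan-5-yl)cyclopent-2-en-1-ol | CC1(C)OCC(CO1)[C@H]2C=C[C@@H](O)C2 | intermediate
6 | (4R)-4-(2,2-dimethyl-1,3-dioxan-5-yl)cyclopent-2-en-1-one | CC1(C)OCC(CO1)[C@H]2C=CC(=O)C2 | intermediate
7 | bromomagnesium C1–C2 enolate of (3S,4R)-4-(2,2-dimethyl-1,3-dioxan-5-yl)-3-ethenylcyclopentanone (not isolated) | C=C[C@@H]1C=C(O[Mg]Br)C[C@H]1C2COC(C)(C)OC2 | intermediate
8 | (2R,3S,4R)-4-(2,2-dimethyl-1,3-dioxan-5-yl)-3-ethenyl-2-methylcyclopentan-1-one | C=C[C@@H]1[C@@H](C)C(=O)C[C@H]1C2COC(C)(C)OC2 | intermediate
9 | (1S,2R,3S,4R)-4-(2,2-dimethyl-1,3-dioxan-5-yl)-3-ethenyl-2-methylcyclopentan-1-ol | C=C[C@@H]1[C@@H](C)[C@@H](O)C[C@H]1C2COC(C)(C)OC2 | intermediate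
10 | hydroxy aldehyde: 9 with formyl in place of ethenyl, same spatial arrangement (not isolated) | O=C[C@@H]1[C@@H](C)[C@@H](O)C[C@H]1C2COC(C)(C)OC2 | intermediate
11 | (1S,2R,3S,4R)-4-(2,2-dimethyl-1,3-dioxan-5-yl)-3-(hydroxymethyl)-2-methylcyclopentan-1-ol | OC[C@@H]1[C@@H](C)[C@@H](O)C[C@H]1C2COC(C)(C)OC2 | intermediate
12 | Meldrum's acid (2,2-dimethyl-1,3-dioxane-4,6-dione) | CC1(C)OC(=O)CC(=O)O1 | starting material
13 | allyl alcohol | C=CCO | starting material
14 | allyl hydrogen malonate | C=CCOC(=O)CC(=O)O | intermediate
15 | allyl (1R,2R,3S,4R)-3-({[3-(allyloxy)-3-oxopropanoyl]oxy}methyl)-4-(2,2-dimethyl-1,3-dioxan-5-yl)-2-methylcyclopentyl propanedioate | C=CCOC(=O)CC(=O)OC[C@@H]1[C@@H](C)[C@H](OC(=O)CC(=O)OCC=C)C[C@H]1C2COC(C)(C)OC2 | intermediate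
16 | but-3-en-1-ol | C=CCCO | starting material
17 | (but-3-en-1-yloxy)(tert-butyl)dimethylsilane | C=CCCO[Si](C)(C)C(C)(C)C | intermediate
18 | (E)-but-2-enal (crotonaldehyde) | C/C=C/C=O | starting material
19 | (E)-5-[(tert-butyldimethylsilyl)oxy]pent-2-enal | CC(C)(C)[Si](C)(C)OCC/C=C/C=O | intermediate
20 | bis-Michael adduct: 15 with a (3R)-5-[(tert-butyldimethylsilyl)oxy]-1-oxopentan-3-yl group on each malonate carbon (malonate carbons undefined) | O=CC[C@@H](CCO[Si](C)(C)C(C)(C)C)C(C(=O)OCC=C)C(=O)OC[C@@H]1[C@@H](C)[C@H](OC(=O)C(C(=O)OCC=C)[C@H](CCO[Si](C)(C)C(C)(C)C)CC=O)C[C@H]1C2COC(C)(C)OC2 | intermediate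
21 | bis(malonic half-acid): 20 with both allyl esters as free carboxylic acids (not isolated) | O=CC[C@@H](CCO[Si](C)(C)C(C)(C)C)C(C(=O)O)C(=O)OC[C@@H]1[C@@H](C)[C@H](OC(=O)C(C(=O)O)[C@H](CCO[Si](C)(C)C(C)(C)C)CC=O)C[C@H]1C2COC(C)(C)OC2 | intermediate
22 | core diester of (3R)-5-(tert-butyldimethylsilyloxy)-3-(2-oxoethyl)pentanoic acid (ring 1R,2R,3S,4R, ketal) | O=CC[C@@H](CCO[Si](C)(C)C(C)(C)C)CC(=O)OC[C@@H]1[C@@H](C)[C@H](OC(=O)C[C@H](CCO[Si](C)(C)C(C)(C)C)CC=O)C[C@H]1C2COC(C)(C)OC2 | intermediate
23 | bis(trimethylsilyl enol ether) of 22 (enol ether geometry mixed) | C[Si](C)(C)OC=C[C@@H](CCO[Si](C)(C)C(C)(C)C)CC(=O)OC[C@@H]1[C@@H](C)[C@H](OC(=O)C[C@H](CCO[Si](C)(C)C(C)(C)C)C=CO[Si](C)(C)C)C[C@H]1C2COC(C)(C)OC2 | intermediate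
24 | acetaldehyde dimethyl acetal (1,1-dimethoxyethane) | CC(OC)OC | starting material
25 | bis(β-methoxy aldehyde): each arm a 5-(tert-butyldimethylsilyloxy)-3-(3-methoxy-1-oxobutan-2-yl)pentanoate, new centres undefined (not isolated) | COC(C)C(C=O)[C@@H](CCO[Si](C)(C)C(C)(C)C)CC(=O)OC[C@@H]1[C@@H](C)[C@H](OC(=O)C[C@H](CCO[Si](C)(C)C(C)(C)C)C(C=O)C(C)OC)C[C@H]1C2COC(C)(C)OC2 | intermediate
26 | core diester of (3S,4E)-3-[2-(tert-butyldimethylsilyloxy)ethyl]-4-formylhex-4-enoic acid (ketal) | C/C=C(/C=O)[C@@H](CCO[Si](C)(C)C(C)(C)C)CC(=O)OC[C@@H]1[C@@H](C)[C@H](OC(=O)C[C@H](CCO[Si](C)(C)C(C)(C)C)/C(C=O)=C\C)C[C@H]1C2COC(C)(C)OC2 | intermediate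
27 | core diester of (3S,4E)-4-formyl-3-(2-hydroxyethyl)hex-4-enoic acid (ketal) | C/C=C(/C=O)[C@@H](CCO)CC(=O)OC[C@@H]1[C@@H](C)[C@H](OC(=O)C[C@H](CCO)/C(C=O)=C\C)C[C@H]1C2COC(C)(C)OC2 | intermediate
28 | core diester of (3S,4E)-4-formyl-3-(2-oxoethyl)hex-4-enoic acid (ketal) | C/C=C(/C=O)[C@@H](CC=O)CC(=O)OC[C@@H]1[C@@H](C)[C@H](OC(=O)C[C@H](CC=O)/C(C=O)=C\C)C[C@H]1C2COC(C)(C)OC2 | intermediate
29 | (1R,2R,3S,4R)-4-(1,3-dihydroxypropan-2-yl)-3-({[(3S,4E)-4-formyl-3-(2-oxoethyl)hex-4-enoyl]oxy}methyl)-2-methylcyclopentyl (3S,4E)-4-formyl-3-(2-oxoethyl)hex-4-enoate | C/C=C(/C=O)[C@@H](CC=O)CC(=O)OC[C@@H]1[C@@H](C)[C@H](OC(=O)C[C@H](CC=O)/C(C=O)=C\C)C[C@H]1C(CO)CO | target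

## Step count and risks

Total: 18 steps. Longest linear sequence: 15 steps (steps 1–7, 9, 12–18, from 1). Steps 8, 10 and 11 are side branches.

**Step 12 (key step).** The second addition may stall, leaving mono-adduct. Reversibility or uncatalysed base-mediated addition may erode facial selectivity. The product aldehyde may enter as an enamine donor and oligomerise with excess enal, and γ-deprotonation of the iminium ion may divert enal into dienamine pathways. Fallback, from 19 (using 11), returning at 22: the arm is made before attachment. Enal 19 is combined with commercial diallyl malonate under the same amine catalysis to give diallyl 2-[(3R)-5-(tert-butyldimethylsilyloxy)-1-oxopentan-3-yl]propanedioate F1. Deallylation with zerovalent palladium and formate, with loss of one CO2, gives (3R)-5-(tert-butyldimethylsilyloxy)-3-(2-oxoethyl)pentanoic acid F2. A two-fold Mitsunobu esterification of diol 11 with F2 (inversion at ring C1 as in step 9) then gives 22 directly.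

**Step 9.** The activated secondary carbinol has an anti hydrogen on C2, so elimination to the trisubstituted cyclopentene may compete with substitution, and inversion of the hindered centre may be incomplete. The still-free primary hydroxyl may also close a bridged ether on the activated secondary carbon before it is acylated. Fallback, from 9, returning at 15: inversion and acylation are separated. Mitsunobu reaction of mono-alcohol 9 with 4-nitrobenzoic acid gives (1R,2R,3S,4R)-4-(2,2-dimethyl-1,3-dioxan-5-yl)-3-ethenyl-2-methylcyclopentyl 4-nitrobenzoate F3. Methanolysis (K2CO3, MeOH) gives (1R,2R,3S,4R)-4-(2,2-dimethyl-1,3-dioxan-5-yl)-3-ethenyl-2-methylcyclopentan-1-ol F4. Ozonolysis with NaBH4 work-up gives (1R,2R,3S,4R)-4-(2,2-dimethyl-1,3-dioxan-5-yl)-3-(hydroxymethyl)-2-methylcyclopentan-1-ol F5. Carbodiimide esterification (EDC, DMAP) with two equivalents of 14 gives 15.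

**Step 5.** Proton transfer between enolate and product may scramble the enolate position and lead to over-methylation or methylation at C5, and some 1,2-addition of the Grignard reagent may occur. Fallback, from 6, returning at 8: the methyl group is installed before the conjugate addition. α-Iodination of 6 (I2, pyridine) gives (4S)-4-(2,2-dimethyl-1,3-dioxan-5-yl)-2-iodocyclopent-2-en-1-one F6. Suzuki–Miyaura coupling with methylboronic acid (PdCl2(dppf), K3PO4) gives (4R)-4-(2,2-dimethyl-1,3-dioxan-5-yl)-2-methylcyclopent-2-en-1-one F7. Copper-catalysed vinyl Grignard addition anti to C4, protonation and base equilibration of C2 (DBU) give 8.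

**Step 13.** In hot triethylammonium formate the free aldehydes may undergo aldol condensation, decarboxylation may be incomplete, and a silyl ether may be lost. Fallback, from 20 through isolated 21, returning at 22: the two events are separated and the thermal step is replaced by a radical one. Deallylation at room temperature with Pd(PPh3)4 and sodium p-toluenesulfinate gives 21. Acridinium photoredox hydrodecarboxylation (9-mesityl-10-methylacridinium tetrafluoroborate, diphenyl disulfide, 2,6-lutidine, trifluoroethanol, blue light) then gives 22. No compound outside the list is made (F0).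

**Step 15.** The silyl triflate may ionise the ring ketal in competition with the acetal, and the enol silane may hydrolyse before it reacts. The product aldehyde may be converted into its dimethyl acetal by the methoxysilane formed and the excess acetal, which would block the elimination. Elimination may also be incomplete or give E/Z mixtures. Fallback, from 23, returning at 26: a Lewis-base-catalysed aldol addition to the free aldehyde replaces the Lewis-acid/acetal pair. LiOAc-catalysed Mukaiyama aldol addition of 23 to acetaldehyde (DMF) gives the bis(β-hydroxy aldehyde), each arm a 5-(tert-butyldimethylsilyloxy)-3-(3-hydroxy-1-oxobutan-2-yl)pentanoate, F8. Mesylation and elimination (MsCl, Et3N) give 26.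

## Further compounds

F1 | step 12 | diallyl 2-[(3R)-5-(tert-butyldimethylsilyloxy)-1-oxopentan-3-yl]propanedioate | C=CCOC(=O)C(C(=O)OCC=C)[C@H](CCO[Si](C)(C)C(C)(C)C)CC=O
F2 | step 12 | (3R)-5-(tert-butyldimethylsilyloxy)-3-(2-oxoethyl)pentanoic acid | O=CC[C@@H](CCO[Si](C)(C)C(C)(C)C)CC(=O)O
F3 | step 9 | (1R,2R,3S,4R)-4-(2,2-dimethyl-1,3-dioxan-5-yl)-3-ethenyl-2-methylcyclopentyl 4-nitrobenzoate | C=C[C@@H]1[C@@H](C)[C@H](OC(=O)c2ccc(cc2)[N+](=O)[O-])C[C@H]1C3COC(C)(C)OC3
F4 | step 9 | (1R,2R,3S,4R)-4-(2,2-dimethyl-1,3-dioxan-5-yl)-3-ethenyl-2-methylcyclopentan-1-ol | C=C[C@@H]1[C@@H](C)[C@H](O)C[C@H]1C2COC(C)(C)OC2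
F5 | step 9 | (1R,2R,3S,4R)-4-(2,2-dimethyl-1,3-dioxan-5-yl)-3-(hydroxymethyl)-2-methylcyclopentan-1-ol | OC[C@@H]1[C@@H](C)[C@H](O)C[C@H]1C2COC(C)(C)OC2
F6 | step 5 | (4S)-4-(2,2-dimethyl-1,3-dioxan-5-yl)-2-iodocyclopent-2-en-1-one | CC1(C)OCC(CO1)[C@H]2C=C(I)C(=O)C2
F7 | step 5 | (4R)-4-(2,2-dimethyl-1,3-dioxan-5-yl)-2-methylcyclopent-2-en-1-one | CC1(C)OCC(CO1)[C@H]2C=C(C)C(=O)C2
F0 | step 13 | none | none
F8 | step 15 | bis(β-hydroxy aldehyde): core diester of 5-(tert-butyldimethylsilyloxy)-3-(3-hydroxy-1-oxobutan-2-yl)pentanoic acid (new centres undefined) | CC(O)C(C=O)[C@@H](CCO[Si](C)(C)C(C)(C)C)CC(=O)OC[C@@H]1[C@@H](C)[C@H](OC(=O)C[C@H](CCO[Si](C)(C)C(C)(C)C)C(C=O)C(C)O)C[C@H]1C2COC(C)(C)OC2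
A1 | alternative 1 | dimethyl 2-[(3R,4E)-3-(tert-butyldimethylsilyloxy)-4-methyl-6-oxohex-4-en-1-ylidene]propanedioate | O=C/C=C(\C)[C@H](O[Si](C)(C)C(C)(C)C)CC=C(C(=O)OC)C(=O)OC
A2 | alternative 1 | dimethyl 2-[(1R,2S,3R,4R)-4-(tert-butyldimethylsilyloxy)-2-formyl-3-methylcyclopentyl]propanedioate | O=C[C@@H]1[C@@H](C)[C@H](O[Si](C)(C)C(C)(C)C)C[C@H]1C(C(=O)OC)C(=O)OC
A3 | alternative 2 | (3R,4R)-4-[(benzyloxy)methyl]-3-(2,2-dimethyl-1,3-dioxan-5-yl)hex-5-enal | O=CC[C@@H](C1COC(C)(C)OC1)[C@H](COCc1ccccc1)C=C
A4 | alternative 2 | (1R,2R,3S,4R)-3-[(benzyloxy)methyl]-4-(2,2-dimethyl-1,3-dioxan-5-yl)-2-methylcyclopentan-1-ol | c1ccccc1COC[C@@H]2[C@@H](C)[C@H](O)C[C@H]2C3COC(C)(C)OC3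
A5 | alternative 3 | (1R,2R,3S,4R)-4-(2,2-dimethyl-1,3-dioxan-5-yl)-2-methyl-3-({[(E)-5-oxopent-3-enoyl]oxy}methyl)cyclopentyl (E)-5-oxopent-3-enoate | O=C/C=C/CC(=O)OC[C@@H]1[C@@H](C)[C@H](OC(=O)C/C=C/C=O)C[C@H]1C2COC(C)(C)OC2
A6 | alternative 3 | ethyl vinyl ether | C=COCC
A7 | alternative 3 | core bis[(cis-2-ethoxy-3,4-dihydro-2H-pyran-4-yl)acetate], ketal | O=C(C[C@H]1C=CO[C@@H](OCC)C1)OC[C@@H]2[C@@H](C)[C@H](OC(=O)C[C@H]3C=CO[C@@H](OCC)C3)C[C@H]2C4COC(C)(C)OC4
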